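**Retrosynthetic overview**

- The route rests on the 1,2,3-trisubstituted benzene ring of the target. Ring carbon C1 (bearing the ester), C2–OH and C3–OH correspond to the α-carbon, the ketone carbon and the γ-oxygenated carbon of a 4-(benzyloxy)acetoacetate that already carries the C23 ester chain, so only the CH carbons C4, C5 and C6 have to be added.
- The benzene ring, the only ring, is formed second to last by disconnecting ring bonds C3–C4 and C1–C6: a formal [3+3] cyclocondensation of the 1,3-bis(trimethylsilyloxy)diene of the chain-bearing keto ester with 1,1,3,3-tetramethoxypropane. Hydrogenolysis of the C3 benzyl ether ends the route.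
- The β-keto ester comes from (S)-20-methyldocosan-1-ol and the benzyloxyacetyl derivative of Meldrum's acid.
- The alcohol is disconnected at C18–C19 into (S)-1-bromo-2-methylbutane, the source of the C20 stereocentre, and a C18 unit from octadecanedioic acid.

Key step: step 10

Remark on the chemistry: the acetal carbon of the THP ethers and the enol ether geometries of the silylated intermediates are left unspecified, since they are removed or end in the arene.

**Route**

Step 1
Reactants: 1 octadecanedioic acid
Product: 2 octadecane-1,18-diol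
Conditions: LiAlH4 (3 equiv), THF, reflux; aqueous NaOH work-up
Reagents that add atoms: none
Why: Exhaustive LiAlH4 reduction of a dicarboxylic acid to the α,ω-diol is a standard hydride reduction, and the substrate carries no other reducible group.

Step 2
Reactants: 2 octadecane-1,18-diol
Product: 3 18-bromooctadecan-1-ol
Conditions: 48% aq. HBr (1.1 equiv), toluene, reflux
Reagents that add atoms: hydrogen bromide, Br
Why: Monobromination of a symmetrical α,ω-diol with aqueous HBr in refluxing toluene (SN2 substitution of the protonated hydroxyl) is selective because the bromo alcohol passes into the toluene phase, where its remaining hydroxyl is poorly activated.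

Step 3
Reactants: 3 18-bromooctadecan-1-ol
Product: 4 2-[(18-bromooctadecyl)oxy]tetrahydro-2H-pyran
Conditions: 3,4-dihydro-2H-pyran (1.5 equiv), pyridinium p-toluenesulfonate (cat.), CH2Cl2, 20 °C
Reagents that add atoms: 3,4-dihydro-2H-pyran, C1=COCCC1
Why: Acid-catalysed addition of the alcohol to the enol ether (tetrahydropyranylation) masks the hydroxyl proton, which would otherwise quench the Grignard reagent of the next step.

Step 4
Reactants: 5 (S)-1-bromo-2-methylbutane; 4 2-[(18-bromooctadecyl)oxy]tetrahydro-2H-pyran
Product: 7 2-{[(S)-20-methyldocosyl]oxy}tetrahydro-2H-pyran, via (S)-2-methylbutylmagnesium bromide 6 (not isolated)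
Conditions: 5 (1.5 equiv), Mg, THF, 40 °C; then 4, Li2CuCl4 (3 mol %), THF, −10 °C → 20 °C; aq. NH4Cl
Reagents that add atoms: none
Why: Copper-catalysed Kochi-type sp3–sp3 cross-coupling of a primary alkyl Grignard reagent with a primary alkyl bromide forms the C18–C19 bond, and the C20 stereocentre, which lies β to magnesium and takes no part in bond making, is carried over unchanged from 5 with (S) configuration.

Step 5
Reactants: 7 2-{[(S)-20-methyldocosyl]oxy}tetrahydro-2H-pyran
Product: 8 (S)-20-methyldocosan-1-ol
Conditions: TsOH·H2O (cat.), MeOH/THF, 40 °C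
Reagents that add atoms: none
Why: Acid-catalysed transacetalisation in methanol removes the THP group as 2-methoxytetrahydropyran without touching the saturated chain or its stereocentre.

Step 6
Reactants: 9 benzyloxyacetyl chloride; 10 Meldrum's acid
Product: 11 5-[2-(benzyloxy)-1-hydroxyethylidene]-2,2-dimethyl-1,3-dioxane-4,6-dione
Conditions: pyridine (2 equiv), CH2Cl2, 0 °C → 20 °C; dilute HCl wash; used crude
Reagents that add atoms: none
Why: C-Acylation of Meldrum's acid by an acid chloride with pyridine as base (Oikawa–Yonemitsu acylation) gives the enolised acyl Meldrum's acid, a stable acylketene precursor.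

Step 7
Reactants: 8 (S)-20-methyldocosan-1-ol; 11 5-[2-(benzyloxy)-1-hydroxyethylidene]-2,2-dimethyl-1,3-dioxane-4,6-dione (1.2 equiv)
Product: 13 (S)-20-methyldocosyl 4-(benzyloxy)-3-oxobutanoate, via (benzyloxyacetyl)ketene 12 (not isolated)
Conditions: toluene, 100 °C
Reagents that add atoms: none
Why: Thermolysis of the acyl Meldrum's acid releases acetone and CO2 to give acylketene 12, which the primary alcohol traps under neutral conditions to give the β-keto ester (Oikawa–Yonemitsu alcoholysis).

Step 8
Reactants: 13 (S)-20-methyldocosyl 4-(benzyloxy)-3-oxobutanoate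
Product: 14 (S)-20-methyldocosyl 4-(benzyloxy)-3-(trimethylsilyloxy)but-2-enoate
Conditions: Me3SiCl (1.5 equiv), Et3N (1.6 equiv), toluene, 20 °C; filtration under argon; used crude
Reagents that add atoms: chlorotrimethylsilane, C[Si](C)(C)Cl
Why: Soft enolisation of the β-keto ester with Et3N and O-silylation by Me3SiCl gives the conjugated 3-silyloxy enoate, the standard first stage of a Chan-type diene preparation.

Step 9
Reactants: 14 (S)-20-methyldocosyl 4-(benzyloxy)-3-(trimethylsilyloxy)but-2-enoate
Product: 16 4-(benzyloxy)-1-[(S)-20-methyldocosyloxy]-1,3-bis(trimethylsilyloxy)buta-1,3-diene, via lithium 4-(benzyloxy)-1-[(S)-20-methyldocosyloxy]-3-(trimethylsilyloxy)buta-1,3-dien-1-olate 15 (not isolated)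
Conditions: LiN(i-Pr)2 (commercial solution, 1.3 equiv), THF, −78 °C; then Me3SiCl (1.5 equiv), −78 → 20 °C; hexane, filtration under argon; used crude
Reagents that add atoms: chlorotrimethylsilane, C[Si](C)(C)Cl
Why: Kinetic γ-deprotonation of the vinylogous ester with LiN(i-Pr)2 at −78 °C gives lithium dienolate 15, whose O-silylation at the ester oxygen furnishes the 1,3-bis(silyloxy)diene, as is established for 4-alkoxyacetoacetates.

Step 10
Reactants: 16 4-(benzyloxy)-1-[(S)-20-methyldocosyloxy]-1,3-bis(trimethylsilyloxy)buta-1,3-diene; 17 1,1,3,3-tetramethoxypropane (1.1 equiv)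
Product: 20 (S)-20-methyldocosyl 3-(benzyloxy)-2-hydroxybenzoate, via open-chain trimethoxy silyl ketene acetal 18 (not isolated), via dimethoxycyclohexanone ester 19 (not isolated)
Conditions: TiCl4 (1.5 equiv), 4 Å molecular sieves, CH2Cl2 (dilute), −78 → 20 °C; then 10% aq. HCl
Reagents that add atoms: none
Why: TiCl4 ionises one acetal of 17 to a methoxycarbenium ion, which the terminal, benzyloxy-bearing carbon of diene 16 attacks in a vinylogous Mukaiyama aldol-type addition (ring bond C3–C4) to give 18, in which the C1 silyl ketene acetal survives. Ionisation of the second acetal and attack by the α-carbon then closes the six-membered carbocycle in a 6-(enolexo)-exo-trig Mukaiyama-type cyclisation (ring bond C1–C6) to give 19; two β-eliminations of methanol and enolisation of the ring ketone deliver the benzene ring with the C2 hydroxyl hydrogen-bonded to the ester. The closest known reaction type is the Chan–Brownbridge formal [3+3] cyclocondensation of 1,3-bis(silyloxy)-1,3-dienes with 1,3-dielectrophiles, including malonaldehyde bis(dimethyl acetal) and 4-alkoxy dienes, which give 3-alkoxysalicylates. No stereocentre is created in the product, because the transient sp3 centres of 18 and 19 are erased on aromatisation, and the remote C20 centre is not involved. The step needs C- rather than O-attack and reaction at the terminal carbon first, which the vinylogous reactivity of the diene (largest coefficient at the γ-carbon) secures, while the symmetrical three-carbon dielectrophile removes any regiochemical question. The primary alkyl ester and the benzyl ether should tolerate TiCl4 at low temperature, and dilution favours ring closure over attack of a second acetal molecule.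

Step 11
Reactants: 20 (S)-20-methyldocosyl 3-(benzyloxy)-2-hydroxybenzoate
Product: 21 gentiside B, (S)-20-methyldocosyl 2,3-dihydroxybenzoate
Conditions: H2 (1 atm), 10% Pd/C, EtOAc/EtOH, 20 °C
Reagents that add atoms: none
Why: Catalytic hydrogenolysis of the benzylic C–O bond over Pd/C frees the C3 phenol, while the primary alkyl ester, the arene and the saturated stereocentre are inert under these conditions.

**Compound list**

1 | octadecanedioic acid | OC(=O)CCCCCCCCCCCCCCCCC(=O)O | starting material
2 | octadecane-1,18-diol | OCCCCCCCCCCCCCCCCCCO | intermediate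
3 | 18-bromooctadecan-1-ol | OCCCCCCCCCCCCCCCCCCBr | intermediate
4 | 2-[(18-bromooctadecyl)oxy]tetrahydro-2H-pyran (racemic at the acetal carbon) | BrCCCCCCCCCCCCCCCCCCOC1CCCCO1 | intermediate
5 | (S)-1-bromo-2-methylbutane | CC[C@H](C)CBr | starting material
6 | (S)-2-methylbutylmagnesium bromide | CC[C@H](C)C[Mg]Br | intermediate
7 | 2-{[(S)-20-methyldocosyl]oxy}tetrahydro-2H-pyran (epimers at the acetal carbon) | CC[C@H](C)CCCCCCCCCCCCCCCCCCCOC1CCCCO1 | intermediate
8 | (S)-20-methyldocosan-1-ol | CC[C@H](C)CCCCCCCCCCCCCCCCCCCO | intermediate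
9 | benzyloxyacetyl chloride | O=C(Cl)COCc1ccccc1 | starting material
10 | Meldrum's acid (2,2-dimethyl-1,3-dioxane-4,6-dione) | CC1(C)OC(=O)CC(=O)O1 | starting material
11 | 5-[2-(benzyloxy)-1-hydroxyethylidene]-2,2-dimethyl-1,3-dioxane-4,6-dione | CC1(C)OC(=O)C(=C(O)COCc2ccccc2)C(=O)O1 | intermediate
12 | (benzyloxyacetyl)ketene, 4-(benzyloxy)but-1-ene-1,3-dione | O=C=CC(=O)COCc1ccccc1 | intermediate
13 | (S)-20-methyldocosyl 4-(benzyloxy)-3-oxobutanoate | CC[C@H](C)CCCCCCCCCCCCCCCCCCCOC(=O)CC(=O)COCc1ccccc1 | intermediate
14 | (S)-20-methyldocosyl 4-(benzyloxy)-3-(trimethylsilyloxy)but-2-enoate (geometry immaterial) | CC[C@H](C)CCCCCCCCCCCCCCCCCCCOC(=O)C=C(O[Si](C)(C)C)COCc1ccccc1 | intermediate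
15 | lithium 4-(benzyloxy)-1-[(S)-20-methyldocosyloxy]-3-(trimethylsilyloxy)buta-1,3-dien-1-olate | CC[C@H](C)CCCCCCCCCCCCCCCCCCCOC(O[Li])=CC(O[Si](C)(C)C)=COCc1ccccc1 | intermediate
16 | 4-(benzyloxy)-1-[(S)-20-methyldocosyloxy]-1,3-bis(trimethylsilyloxy)buta-1,3-diene (geometry immaterial) | CC[C@H](C)CCCCCCCCCCCCCCCCCCCOC(O[Si](C)(C)C)=CC(O[Si](C)(C)C)=COCc1ccccc1 | intermediate
17 | 1,1,3,3-tetramethoxypropane | COC(OC)CC(OC)OC | starting material
18 | 4-(benzyloxy)-5,7,7-trimethoxy-1-[(S)-20-methyldocosyloxy]-1-(trimethylsilyloxy)hept-1-en-3-one (open-chain adduct, diastereomer mixture) | CC[C@H](C)CCCCCCCCCCCCCCCCCCCOC(O[Si](C)(C)C)=CC(=O)C(OCc1ccccc1)C(OC)CC(OC)OC | intermediate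
19 | (S)-20-methyldocosyl 3-(benzyloxy)-4,6-dimethoxy-2-oxocyclohexane-1-carboxylate (diastereomer mixture) | CC[C@H](C)CCCCCCCCCCCCCCCCCCCOC(=O)C1C(OC)CC(OC)C(OCc2ccccc2)C1=O | intermediate
20 | (S)-20-methyldocosyl 3-(benzyloxy)-2-hydroxybenzoate | CC[C@H](C)CCCCCCCCCCCCCCCCCCCOC(=O)c1cccc(OCc2ccccc2)c1O | intermediate
21 | gentiside B, (S)-20-methyldocosyl 2,3-dihydroxybenzoate | CC[C@H](C)CCCCCCCCCCCCCCCCCCCOC(=O)c1cccc(O)c1O | target

**Step count**

Total: 11 steps. Longest linear sequence: 10 steps (steps 1–5 and 7–11, from octadecanedioic acid); step 6 is a one-step side branch.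

**Steps most likely to fail**

Step 10 (key step). The long-chain diene may crystallise from CH2Cl2 at −78 °C, so that the reaction starts only on warming. Adventitious HCl may protodesilylate the diene back to keto ester 13 before C–C bond formation. A second acetal molecule may add to the α-carbon in competition with ring closure, giving oligomers. Partial Lewis-acid loss of the benzyl ether would be harmless, since it would give 21 directly.

The fallback keeps the same ring construction but carries it out on a small ester and attaches the chain last. It sets out from 11 and returns at 20. Heating 11 with methanol in toluene should give methyl 4-(benzyloxy)-3-oxobutanoate F1. Silylation with Me3SiCl and Et3N should give methyl 4-(benzyloxy)-3-(trimethylsilyloxy)but-2-enoate F2. Deprotonation with LiN(i-Pr)2 at −78 °C should give lithium 4-(benzyloxy)-1-methoxy-3-(trimethylsilyloxy)buta-1,3-dien-1-olate F3, and Me3SiCl should convert it into the distillable 4-(benzyloxy)-1-methoxy-1,3-bis(trimethylsilyloxy)buta-1,3-diene F4. TiCl4-mediated cyclocondensation of F4 with 17 in CH2Cl2 should pass through 4-(benzyloxy)-1,5,7,7-tetramethoxy-1-(trimethylsilyloxy)hept-1-en-3-one F5 and methyl 3-(benzyloxy)-4,6-dimethoxy-2-oxocyclohexane-1-carboxylate F6 to methyl 3-(benzyloxy)-2-hydroxybenzoate F7. Saponification with LiOH in THF/MeOH/H2O should give 3-(benzyloxy)-2-hydroxybenzoic acid F8. Mitsunobu esterification of F8 with alcohol 8 (PPh3, diisopropyl azodicarboxylate, THF, 0 → 20 °C) should then give 20, because the more acidic carboxyl group reacts in preference to the hydrogen-bonded phenol.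

Step 9. γ-Deprotonation of the waxy, poorly soluble silyl enol ether at −78 °C may be incomplete. Partial C-silylation may occur, and the ketene acetal may hydrolyse during concentration and filtration.

The fallback sets out from 13 and returns at 16. It replaces the stepwise hard enolisation by a one-flask double soft enolisation: 13 is treated with Me3SiOTf (2.2 equiv) and Et3N (2.5 equiv) in Et2O at 0 °C, the ammonium triflate layer is separated under argon, and the ether layer is concentrated to give 16 directly. No strong base is used, 14 and 15 are bypassed, and no compound outside the list is formed (F0).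

Step 4. Transmetallation and coupling of the β-branched Grignard reagent may be slow. Wurtz homocoupling and reduction or elimination of the long-chain bromide would then compete, and the hydrocarbon by-products are hard to separate from the C23 product.

The fallback replaces the cross-coupling by alkylation of a sulfone-stabilised carbanion. It sets out from 4 and returns at 7. Bromide 4 is treated with PhSO2Na in DMF at 80 °C to give 2-{[18-(phenylsulfonyl)octadecyl]oxy}tetrahydro-2H-pyran F9. Deprotonation with n-BuLi in THF/DMPU at −78 °C should give 2-{[18-lithio-18-(phenylsulfonyl)octadecyl]oxy}tetrahydro-2H-pyran F10. Alkylation of F10 with bromide 5 (−78 → 20 °C) should give 2-{[(20S)-20-methyl-18-(phenylsulfonyl)docosyl]oxy}tetrahydro-2H-pyran F11 as a mixture of C18 epimers. Reductive desulfonylation with Mg turnings in MeOH should remove the sulfonyl group and the C18 stereocentre to give 7, with the C20 centre untouched.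

**Further compounds**

F1 | step 10 | methyl 4-(benzyloxy)-3-oxobutanoate | COC(=O)CC(=O)COCc1ccccc1
F2 | step 10 | methyl 4-(benzyloxy)-3-(trimethylsilyloxy)but-2-enoate | COC(=O)C=C(O[Si](C)(C)C)COCc1ccccc1
F3 | step 10 | lithium 4-(benzyloxy)-1-methoxy-3-(trimethylsilyloxy)buta-1,3-dien-1-olate | COC(O[Li])=CC(O[Si](C)(C)C)=COCc1ccccc1
F4 | step 10 | 4-(benzyloxy)-1-methoxy-1,3-bis(trimethylsilyloxy)buta-1,3-diene | COC(O[Si](C)(C)C)=CC(O[Si](C)(C)C)=COCc1ccccc1
F5 | step 10 | 4-(benzyloxy)-1,5,7,7-tetramethoxy-1-(trimethylsilyloxy)hept-1-en-3-one | COC(O[Si](C)(C)C)=CC(=O)C(OCc1ccccc1)C(OC)CC(OC)OC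
F6 | step 10 | methyl 3-(benzyloxy)-4,6-dimethoxy-2-oxocyclohexane-1-carboxylate | COC(=O)C1C(OC)CC(OC)C(OCc2ccccc2)C1=O
F7 | step 10 | methyl 3-(benzyloxy)-2-hydroxybenzoate | COC(=O)c1cccc(OCc2ccccc2)c1O
F8 | step 10 | 3-(benzyloxy)-2-hydroxybenzoic acid | OC(=O)c1cccc(OCc2ccccc2)c1O
F0 | step 9 | none | none
F9 | step 4 | 2-{[18-(phenylsulfonyl)octadecyl]oxy}tetrahydro-2H-pyran | O=S(=O)(CCCCCCCCCCCCCCCCCCOC1CCCCO1)c1ccccc1
F10 | step 4 | 2-{[18-lithio-18-(phenylsulfonyl)octadecyl]oxy}tetrahydro-2H-pyran | [Li]C(CCCCCCCCCCCCCCCCCOC1CCCCO1)S(=O)(=O)c1ccccc1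
F11 | step 4 | 2-{[(20S)-20-methyl-18-(phenylsulfonyl)docosyl]oxy}tetrahydro-2H-pyran | CC[C@H](C)CC(CCCCCCCCCCCCCCCCCOC1CCCCO1)S(=O)(=O)c1ccccc1
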